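**Retrosynthetic overview**
1. Endgame: the C6 veratroate is carried from the start; the C10 angelate comes from a C10 ketone (Luche reduction, then Mitsunobu inversion); the C4 hydroxyl comes from a C4 formyl group (Baeyer–Villiger, retention).
2. Key disconnection: the ring-fusion bond C1–C5 and the cyclopentane bond C3–C4 are cut together, which opens the seven-membered and the five-membered ring at once and leads to an open-chain enal that carries a 1-acyl-1-methylcyclopropane.
3. Enabling feature: in the cyclopentane C1–C2–C3–C4–C5, quaternary C1 sits next to oxygenated C10 and C5 sits next to oxygenated C4. With C10 as a ketone, C1–C2–C3 is an acylcyclopropane (latent C1 enolate and C3 electrophile); with a formyl group standing in for the C4 oxygen, C5=C4 is an enal (C5 electrophile, C4 enolate). The two polar pairs match across the 5/7 ring fusion.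
4. Ring order forward: seven-membered ring (C1–C5) first, cyclopentane (C3–C4) second, in one flask; the precursor is built linearly from (S)-glycidyl trityl ether, acetylide, veratroyl chloride, 1-methylcyclopropanecarbonyl chloride, a methyl cuprate and a formyl ylide.

Key step: step 9

Remark (numbering): daucane numbering is used: C1 quaternary ring-fusion carbon (CH3), C2/C3 ring CH2, C4 carbinol carbon (isopropyl), C5 ring-fusion CH, C6 CH–O-veratroyl, C7 CH2, C8 C(CH3)=, C9 =CH, C10 CH–O-angeloyl; β is the face of the C1 methyl group. The target is (1S,4R,5S,6S,10R), with a (Z)-2-methylbut-2-enoate (angelate).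
Remark (bookkeeping): coupling partners that bring carbon into the route are numbered reactants; the line "Reagents that add atoms" lists only unnumbered reagents.
Assumption: 1-methylcyclopropanecarbonyl chloride is bought (otherwise one step from the commercial acid with oxalyl chloride).

Step 1
Reactants: 1 isobutyltriphenylphosphonium bromide; 2 ethyl formate
Product: 4 3-methyl-2-(triphenylphosphoranylidene)butanal, via (2-methylpropylidene)triphenylphosphorane 3 (not isolated)
Conditions: n-BuLi, THF, 0 °C; then 2, 0 °C to rt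
Reagents that add atoms: none
Why: Deprotonation gives the non-stabilised ylide 3, whose C-formylation by ethyl formate (acylation of a phosphorus ylide) and loss of ethanol should give the formyl-stabilised ylide 4, with no stereocentre involved.

Step 2
Reactants: 5 (S)-glycidyl trityl ether; 6 lithium acetylide–ethylenediamine complex (LiC≡CH·H2NCH2CH2NH2)
Product: 7 (S)-1-(trityloxy)pent-4-yn-2-ol
Conditions: DMSO, rt; then H2O
Reagents that add atoms: none
Why: The acetylide opens the epoxide by SN2 attack at the unsubstituted carbon (epoxide ring opening), so the stereocentre of 5, the later C6, is carried over untouched.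

Step 3
Reactants: 7 (S)-1-(trityloxy)pent-4-yn-2-ol; 8 3,4-dimethoxybenzoyl chloride
Product: 9 (S)-1-(trityloxy)pent-4-yn-2-yl 3,4-dimethoxybenzoate
Conditions: pyridine, DMAP (catalytic), CH2Cl2, 0 °C to rt
Reagents that add atoms: none
Why: DMAP-catalysed acylation of the secondary alcohol with the acid chloride (esterification) installs the veratroate early, where it also serves as the protecting group of the C6 oxygen, without touching the stereocentre.

Step 4
Reactants: 9 (S)-1-(trityloxy)pent-4-yn-2-yl 3,4-dimethoxybenzoate; 10 1-methylcyclopropanecarbonyl chloride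
Product: 11 (S)-6-(1-methylcyclopropyl)-6-oxo-1-(trityloxy)hex-4-yn-2-yl 3,4-dimethoxybenzoate
Conditions: PdCl2(PPh3)2 (2 mol%), CuI (4 mol%), Et3N, THF, rt
Reagents that add atoms: none
Why: Acyl Sonogashira coupling joins the terminal alkyne, as its copper acetylide, with the acylpalladium species formed from the acid chloride and zerovalent palladium, under conditions that should tolerate the aryl ester and the trityl ether.

Step 5
Reactants: 11 (S)-6-(1-methylcyclopropyl)-6-oxo-1-(trityloxy)hex-4-yn-2-yl 3,4-dimethoxybenzoate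
Product: 12 (2S,4Z)-4-methyl-6-(1-methylcyclopropyl)-6-oxo-1-(trityloxy)hex-4-en-2-yl 3,4-dimethoxybenzoate
Conditions: Me2CuLi (from MeLi and CuI), THF, −78 °C; then aqueous NH4Cl, −78 °C
Reagents that add atoms: lithium dimethylcuprate, Me2CuLi ([Li+].C[Cu-]C)
Why: Syn carbocupration of the ynone (conjugate addition of a Gilman cuprate) and protonation at low temperature should place the new methyl group trans to the ketone, hence the chain CH2 cis to the carbonyl as in the (Z)-enone, while the aryl ester and the cyclopropane are left alone.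

Step 6
Reactants: 12 (2S,4Z)-4-methyl-6-(1-methylcyclopropyl)-6-oxo-1-(trityloxy)hex-4-en-2-yl 3,4-dimethoxybenzoate
Product: 13 (2S,4Z)-1-hydroxy-4-methyl-6-(1-methylcyclopropyl)-6-oxohex-4-en-2-yl 3,4-dimethoxybenzoate
Conditions: TsOH·H2O (catalytic), MeOH/CH2Cl2, 0 °C
Reagents that add atoms: none
Why: Acid-catalysed methanolysis of the trityl ether (SN1 through the trityl cation) should free the primary alcohol at 0 °C without migration of the secondary veratroate.

Step 7
Reactants: 13 (2S,4Z)-1-hydroxy-4-methyl-6-(1-methylcyclopropyl)-6-oxohex-4-en-2-yl 3,4-dimethoxybenzoate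
Product: 14 (2S,4Z)-4-methyl-6-(1-methylcyclopropyl)-1,6-dioxohex-4-en-2-yl 3,4-dimethoxybenzoate
Conditions: Dess–Martin periodinane, CH2Cl2, 0 °C to rt
Reagents that add atoms: none
Why: Dess–Martin oxidation converts the primary alcohol into the aldehyde under near-neutral conditions that should neither epimerise the α-aroyloxy centre nor touch the enone and the acylcyclopropane.

Step 8
Reactants: 14 (2S,4Z)-4-methyl-6-(1-methylcyclopropyl)-1,6-dioxohex-4-en-2-yl 3,4-dimethoxybenzoate; 4 3-methyl-2-(triphenylphosphoranylidene)butanal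
Product: 15 (2E,4S,6Z)-2-isopropyl-6-methyl-8-(1-methylcyclopropyl)-1,8-dioxoocta-2,6-dien-4-yl 3,4-dimethoxybenzoate
Conditions: toluene, 80 °C
Reagents that add atoms: none
Why: Wittig olefination with the formyl-stabilised ylide reacts only at the aldehyde and should give the (E)-enal, with the oxygen-bearing carbon trans to CHO, as is usual for stabilised ylides.

Step 9
Reactants: 15 (2E,4S,6Z)-2-isopropyl-6-methyl-8-(1-methylcyclopropyl)-1,8-dioxoocta-2,6-dien-4-yl 3,4-dimethoxybenzoate
Product: 18 (1S,4R,5S,6S)-4β-formyl-6α-(3,4-dimethoxybenzoyloxy)dauc-8-en-10-one, via γ-iodo magnesium enolate 16 (not isolated), via aldehyde magnesium enolate 17 (not isolated)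
Conditions: MgI2 (1.2 equiv), THF (0.01 M), 60 °C
Reagents that add atoms: none
Why: Proposed new method: MgI2 serves as Lewis acid and iodide source, so that iodide opens the ketone-activated cyclopropane of 15 at a CH2 carbon (reversible homo-conjugate addition) to the γ-iodo enolate 16, whose carbon C1 adds to C5 of the tethered enal (Michael addition) to give the aldehyde enolate 17, which then displaces iodide at C3 (enolate C-alkylation) and returns MgI2. The closest known reaction types are the MgI2-mediated ring expansion of acylcyclopropanes with imines (ring opening, Mannich addition, N-alkylation) and the iodide-induced ring opening of cyclopropyl ketones with aldol trapping; new here are an enal as the two-carbon partner and a C-alkylation as the closing event. The seven-membered ring closes by 7-exo-trig Michael addition, eased by the (Z)-enone and three sp2 carbons in the five-atom tether, and the cyclopentane closes by 5-exo-tet alkylation, against which O-alkylation would need a seven-membered ring. C5 is controlled by C6: A(1,3) strain to the isopropyl group holds H-6 in the enal plane, and the enolate, tied to C7, can only add anti to the aroyloxy group; C1 is set in the same transition state, in which the enal carbon C4 lies next to the small C1 methyl group and away from the C10 oxygen, which should give the trans ring fusion. C4 is set in the alkylation, where the isopropyl group eclipses H-5 (A(1,2) strain) and C3 therefore enters so that the formyl group ends cis to C6, the place of the later hydroxyl. The step needs Michael rather than aldol addition of 16, secured by ring size (1,2-addition would close a nine-membered ring), and it needs every stage before the alkylation to be reversible, so that unproductive iodide adducts return to 15.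

Step 10
Reactants: 18 (1S,4R,5S,6S)-4β-formyl-6α-(3,4-dimethoxybenzoyloxy)dauc-8-en-10-one
Product: 20 (1S,4R,5S,6S)-4β-hydroxy-6α-(3,4-dimethoxybenzoyloxy)dauc-8-en-10-one, via 4β-formate 19 (not isolated)
Conditions: mCPBA, NaHCO3, CH2Cl2, 0 °C to rt; then KHCO3 (catalytic), MeOH, rt
Reagents that add atoms: mCPBA, 3-chloroperoxybenzoic acid (OOC(=O)c1cccc(Cl)c1)
Why: Baeyer–Villiger oxidation of the aldehyde on a quaternary carbon should proceed by migration of the tertiary alkyl group with retention at C4 to the formate 19, the electron-poor enone double bond resisting epoxidation, and mild methanolysis then removes only the formate.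

Step 11
Reactants: 20 (1S,4R,5S,6S)-4β-hydroxy-6α-(3,4-dimethoxybenzoyloxy)dauc-8-en-10-one
Product: 21 (1S,4R,5S,6S,10S)-6α-(3,4-dimethoxybenzoyloxy)dauc-8-ene-4β,10β-diol
Conditions: NaBH4, CeCl3·7H2O, MeOH, −78 °C
Reagents that add atoms: none
Why: Luche 1,2-reduction of the enone, in which hydride should enter on the face opposite the pseudo-axial C1 methyl group (as with ketones next to an angular methyl group) to give the 10β-alcohol, while CeCl3 suppresses conjugate reduction and the aryl ester is not touched.

Step 12
Reactants: 21 (1S,4R,5S,6S,10S)-6α-(3,4-dimethoxybenzoyloxy)dauc-8-ene-4β,10β-diol; 22 angelic acid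
Product: 23 (1S,4R,5S,6S,10R)-10α-angeloyloxy-6α-(3,4-dimethoxybenzoyloxy)dauc-8-en-4β-ol (target)
Conditions: PPh3, diisopropyl azodicarboxylate (DIAD), toluene, 0 °C to rt
Reagents that add atoms: none
Why: Mitsunobu esterification turns the secondary allylic C10 hydroxyl into an oxyphosphonium leaving group that angelate should displace by SN2 with inversion to the 10α-ester, the tertiary C4 hydroxyl being inert and SN2′ attack at the fully substituted C8 disfavoured.

**Compound list**
1 | isobutyltriphenylphosphonium bromide | CC(C)C[P+](c1ccccc1)(c1ccccc1)c1ccccc1.[Br-] | starting material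
2 | ethyl formate | CCOC=O | starting material
3 | (2-methylpropylidene)triphenylphosphorane | CC(C)C=P(c1ccccc1)(c1ccccc1)c1ccccc1 | intermediate
4 | 3-methyl-2-(triphenylphosphoranylidene)butanal | CC(C)C(C=O)=P(c1ccccc1)(c1ccccc1)c1ccccc1 | intermediate
5 | (S)-glycidyl trityl ether, (S)-2-(trityloxymethyl)oxirane | C1O[C@@H]1COC(c1ccccc1)(c1ccccc1)c1ccccc1 | starting material
6 | lithium acetylide–ethylenediamine complex | [Li+].[C-]#C.NCCN | starting material
7 | (S)-1-(trityloxy)pent-4-yn-2-ol | C#CC[C@H](O)COC(c1ccccc1)(c1ccccc1)c1ccccc1 | intermediate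
8 | 3,4-dimethoxybenzoyl chloride (veratroyl chloride) | COc1ccc(cc1OC)C(Cl)=O | starting material
9 | (S)-1-(trityloxy)pent-4-yn-2-yl 3,4-dimethoxybenzoate | C#CC[C@H](OC(=O)c1ccc(OC)c(OC)c1)COC(c1ccccc1)(c1ccccc1)c1ccccc1 | intermediate
10 | 1-methylcyclopropanecarbonyl chloride | CC1(CC1)C(Cl)=O | starting material
11 | (S)-6-(1-methylcyclopropyl)-6-oxo-1-(trityloxy)hex-4-yn-2-yl 3,4-dimethoxybenzoate | CC1(CC1)C(=O)C#CC[C@H](OC(=O)c1ccc(OC)c(OC)c1)COC(c1ccccc1)(c1ccccc1)c1ccccc1 | intermediate
12 | (2S,4Z)-4-methyl-6-(1-methylcyclopropyl)-6-oxo-1-(trityloxy)hex-4-en-2-yl 3,4-dimethoxybenzoate | CC1(CC1)C(=O)/C=C(C)\C[C@H](OC(=O)c1ccc(OC)c(OC)c1)COC(c1ccccc1)(c1ccccc1)c1ccccc1 | intermediate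
13 | (2S,4Z)-1-hydroxy-4-methyl-6-(1-methylcyclopropyl)-6-oxohex-4-en-2-yl 3,4-dimethoxybenzoate | CC1(CC1)C(=O)/C=C(C)\C[C@H](OC(=O)c1ccc(OC)c(OC)c1)CO | intermediate
14 | (2S,4Z)-4-methyl-6-(1-methylcyclopropyl)-1,6-dioxohex-4-en-2-yl 3,4-dimethoxybenzoate | CC1(CC1)C(=O)/C=C(C)\C[C@H](OC(=O)c1ccc(OC)c(OC)c1)C=O | intermediate
15 | (2E,4S,6Z)-2-isopropyl-6-methyl-8-(1-methylcyclopropyl)-1,8-dioxoocta-2,6-dien-4-yl 3,4-dimethoxybenzoate | CC1(CC1)C(=O)/C=C(C)\C[C@H](OC(=O)c1ccc(OC)c(OC)c1)/C=C(\C(C)C)C=O | intermediate
16 | ring-opened γ-iodo magnesium enolate of 15 (enolate geometry open) | CC(CCI)=C(O[Mg]I)/C=C(C)\C[C@H](OC(=O)c1ccc(OC)c(OC)c1)/C=C(\C(C)C)C=O | intermediate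
17 | seven-membered Michael adduct as aldehyde magnesium enolate (C1 bears CH3 and CH2CH2I; enolate geometry open) | O=C1C=C(C)C[C@H](OC(=O)c2ccc(OC)c(OC)c2)[C@@H](C(C(C)C)=CO[Mg]I)[C@]1(C)CCI | intermediate
18 | (1S,4R,5S,6S)-4β-formyl-6α-(3,4-dimethoxybenzoyloxy)dauc-8-en-10-one (trans-fused 5/7 bicycle; 1β-CH3, 5α-H, 4α-isopropyl) | O=C1C=C(C)C[C@H](OC(=O)c2ccc(OC)c(OC)c2)[C@@H]2[C@]1(C)CC[C@@]2(C=O)C(C)C | intermediate
19 | (1S,4R,5S,6S)-4β-formyloxy-6α-(3,4-dimethoxybenzoyloxy)dauc-8-en-10-one | O=C1C=C(C)C[C@H](OC(=O)c2ccc(OC)c(OC)c2)[C@@H]2[C@]1(C)CC[C@@]2(OC=O)C(C)C | intermediate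
20 | (1S,4R,5S,6S)-4β-hydroxy-6α-(3,4-dimethoxybenzoyloxy)dauc-8-en-10-one | O=C1C=C(C)C[C@H](OC(=O)c2ccc(OC)c(OC)c2)[C@@H]2[C@]1(C)CC[C@@]2(O)C(C)C | intermediate
21 | (1S,4R,5S,6S,10S)-6α-(3,4-dimethoxybenzoyloxy)dauc-8-ene-4β,10β-diol | O[C@H]1C=C(C)C[C@H](OC(=O)c2ccc(OC)c(OC)c2)[C@@H]2[C@]1(C)CC[C@@]2(O)C(C)C | intermediate
22 | angelic acid, (Z)-2-methylbut-2-enoic acid | C/C=C(/C)C(O)=O | starting material
23 | (1S,4R,5S,6S,10R)-10α-angeloyloxy-6α-(3,4-dimethoxybenzoyloxy)dauc-8-en-4β-ol | C/C=C(/C)C(=O)O[C@@H]1C=C(C)C[C@H](OC(=O)c2ccc(OC)c(OC)c2)[C@@H]2[C@]1(C)CC[C@@]2(O)C(C)C | target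

**Step count and risks**
Total steps: 12. Longest linear sequence: 11 steps (steps 2 to 12).

Steps most likely to fail:

Step 9 (Proposed new method). What may go wrong: the ring-opened enolate may re-close to the cyclopropane faster than it undergoes the seven-membered Michael closure; intermolecular Michael addition may compete; the aldehyde enolate may be protonated before it alkylates; the ring fusion may close cis. Fallback with known reactions, from 15 back to 18: TMSI (TMSCl, NaI, MeCN, −20 °C; NaHCO3 work-up, which also returns the enal from its iodide adduct) opens the acylcyclopropane to the γ-iodo ketone (2E,4S,6Z)-11-iodo-2-isopropyl-6,9-dimethyl-1,8-dioxoundeca-2,6-dien-4-yl 3,4-dimethoxybenzoate F1. Soft enolisation (TMSOTf, Et3N, CH2Cl2, −78 °C) gives the trimethylsilyl dienol ether of that ketone F2, with no free enolate and hence no re-closure. TiCl4 (CH2Cl2, −78 °C, high dilution) then effects an intramolecular Mukaiyama–Michael addition to the seven-membered γ-iodo aldehyde F3, in which C1 is quaternary. t-BuOK (THF, 0 °C) closes the cyclopentane by intramolecular aldehyde enolate alkylation to 18.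

Step 11. What may go wrong: poor or reversed facial selectivity of hydride delivery at C10, because the seven-membered enone is flexible. Fallback from 20, ending at 23: the endgame is made stereoconvergent. The epimers are separated; the 10α-alcohol 6α-(3,4-dimethoxybenzoyloxy)dauc-8-ene-4β,10α-diol F4 is esterified with retention by the mixed-anhydride method (angelic acid, 2,4,6-trichlorobenzoyl chloride, Et3N, toluene; then F4, 80 °C) to give 23, while any 10β-alcohol 21 goes through step 12.

Step 12. What may go wrong: elimination or allylic transposition of the oxyphosphonium ion, slow substitution at the neopentylic centre, or phosphine-induced isomerisation of the angelate to the tiglate. Fallback from 21, ending at 23: Mitsunobu inversion with 4-nitrobenzoic acid (PPh3, DIAD, toluene) gives 10α-(4-nitrobenzoyloxy)-6α-(3,4-dimethoxybenzoyloxy)dauc-8-en-4β-ol F5; selective methanolysis of the activated ester (K2CO3, MeOH, 0 °C) gives the 10α-alcohol F4; mixed-anhydride angeloylation with retention, as in the fallback for step 11, gives 23.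

**Further compounds**
F1 | step 9 | (2E,4S,6Z)-11-iodo-2-isopropyl-6,9-dimethyl-1,8-dioxoundeca-2,6-dien-4-yl 3,4-dimethoxybenzoate (C9 epimers) | CC(CCI)C(=O)/C=C(C)\C[C@H](OC(=O)c1ccc(OC)c(OC)c1)/C=C(\C(C)C)C=O
F2 | step 9 | trimethylsilyl dienol ether of F1 | CC(CCI)=C(O[Si](C)(C)C)/C=C(C)\C[C@H](OC(=O)c1ccc(OC)c(OC)c1)/C=C(\C(C)C)C=O
F3 | step 9 | seven-membered γ-iodo aldehyde (Michael adduct, aldehyde α-carbon epimers) | O=C1C=C(C)C[C@H](OC(=O)c2ccc(OC)c(OC)c2)[C@@H](C(C=O)C(C)C)[C@]1(C)CCI
F4 | step 11 | 6α-(3,4-dimethoxybenzoyloxy)dauc-8-ene-4β,10α-diol | O[C@@H]1C=C(C)C[C@H](OC(=O)c2ccc(OC)c(OC)c2)[C@@H]2[C@]1(C)CC[C@@]2(O)C(C)C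
F5 | step 12 | 10α-(4-nitrobenzoyloxy)-6α-(3,4-dimethoxybenzoyloxy)dauc-8-en-4β-ol | O=C(O[C@@H]1C=C(C)C[C@H](OC(=O)c2ccc(OC)c(OC)c2)[C@@H]2[C@]1(C)CC[C@@]2(O)C(C)C)c1ccc(cc1)[N+](=O)[O-]
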